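**Retrosynthetic overview**

1. The target holds two trans-2,3-diaryl-2,3-dihydrobenzofurans: DHB 1 (O1, C2 bearing ring D, C3 bearing ring C, fused to ring B through C3a/C7a, (2S,3S)) and DHB 2 ((2R,3R), fused to ring C). The last disconnections are the six benzyl ethers and the bond between C4 of ring B and the (E)-styryl arm, the latter made by a Heck reaction on a C4 bromide.
2. The strategy rests on this feature: C3 of DHB 1 is benzylic and ortho to O1 on ring B, so C3–C3a–C7a–O1 is a latent ortho-quinone methide, and C2 carries only ring D and the oxygen. A (4+1) annulation with a 4-benzyloxybenzyl sulfonium ylide of a C2-symmetric thiolane therefore forms C2–C3 and C2–O1 on a substrate that already holds DHB 2.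
3. Bromine stands in for the styryl arm until after the annulation. An ortho-styryl benzhydryl cation is a pentadienyl cation, which closes to an indane (Nazarov-type) under the acid needed to make the sulfone.
4. The sulfone comes from the Grignard reagent of 5-bromo-DHB 2 and 4-(benzyloxy)-2-bromo-6-hydroxybenzaldehyde, followed by TolSO2H. DHB 2 comes from an enantioselective donor/donor carbene C–H insertion and acid epimerisation to trans.
5. Ring order: the dihydrofuran ring of DHB 2 (step 6), then the dihydrofuran ring of DHB 1 (step 15).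

Key step: step 15

Remark on the thiolane antipode: the (2S,5S)-thiolane is assumed to give (2S,3S)-DHB 1. This transposes the known sense of its benzylides in aldehyde epoxidation (aryl syn to the sulfur lone pair, attack anti to the methyl group cis to the ylide carbon, inversion on closure), with the change in CIP priorities taken into account. The enantiomeric salt is the remedy if a test shows the opposite sense.

Remark on the dirhodium catalyst: Rh2(R-PTAD)4 is assumed to be the antipode that delivers the (3R) centre of DHB 2. If a test run shows the opposite sense, Rh2(S-PTAD)4 is used and nothing else changes.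

Abbreviations: Bn = benzyl. "DHB 2-yl" = (2R,3R)-7-(benzyloxy)-2-[4-(benzyloxy)phenyl]-3-[3,5-bis(benzyloxy)phenyl]-2,3-dihydro-1-benzofuran-5-yl.

**Route**

Step 1
Reactants: 1 5-bromo-2,3-dihydroxybenzaldehyde
Product: 3 3-(benzyloxy)-5-bromo-2-hydroxybenzaldehyde, via disodium catecholate 2 (not isolated)
Conditions: NaH (2.1 equiv), DMSO, 20 °C; BnBr (1.0 equiv); aq. HCl
Reagents that add atoms: benzyl bromide, BrCc1ccccc1
Why: The dianion is alkylated at the more nucleophilic 3-phenoxide because the 2-phenoxide is delocalised into and chelated by the formyl group (regioselective Williamson etherification of a 2,3-dihydroxybenzaldehyde dianion).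

Step 2
Reactants: 3 3-(benzyloxy)-5-bromo-2-hydroxybenzaldehyde; 4 4-(benzyloxy)benzyl chloride
Product: 5 3-(benzyloxy)-2-{[4-(benzyloxy)benzyl]oxy}-5-bromobenzaldehyde
Conditions: K2CO3, KI (cat.), DMF, 60 °C
Reagents that add atoms: none
Why: Williamson etherification of the remaining hydrogen-bonded phenol with a reactive benzylic chloride under iodide catalysis; it installs the CH2 that becomes C2 of DHB 2 together with its aryl group.

Step 3
Reactants: 5 3-(benzyloxy)-2-{[4-(benzyloxy)benzyl]oxy}-5-bromobenzaldehyde; 6 1,3-bis(benzyloxy)-5-bromobenzene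
Product: 8 {3-(benzyloxy)-2-{[4-(benzyloxy)benzyl]oxy}-5-bromophenyl}[3,5-bis(benzyloxy)phenyl]methanol (racemic), via aryl Grignard reagent 7 (not isolated)
Conditions: 6, Mg, THF, 40 °C; then 5, THF, −78 → 0 °C; H2O
Reagents that add atoms: none
Why: Grignard addition to the aldehyde; the aryl bromide of 5 does not exchange with an arylmagnesium reagent at low temperature, and the new carbinol centre is racemic and is removed in step 4.

Step 4
Reactants: 8 the diarylmethanol
Product: 9 {3-(benzyloxy)-2-{[4-(benzyloxy)benzyl]oxy}-5-bromophenyl}[3,5-bis(benzyloxy)phenyl]methanone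
Conditions: MnO2, CH2Cl2, rt
Reagents that add atoms: none
Why: MnO2 oxidises the doubly benzylic alcohol to the diaryl ketone and leaves the benzyl ethers and the aryl bromide untouched (benzylic alcohol oxidation).

Step 5
Reactants: 9 the diaryl ketone
Product: 10 hydrazone of ketone 9 (E/Z mixture)
Conditions: N2H4·H2O, AcOH (cat.), EtOH, 80 °C
Reagents that add atoms: hydrazine hydrate, NN.O
Why: Acid-catalysed condensation of hydrazine with the diaryl ketone gives the free hydrazone, the precursor of a donor/donor diazo compound; the E/Z ratio is of no consequence.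

Step 6
Reactants: 10 hydrazone of ketone 9
Product: 12 (2S,3R)-7-(benzyloxy)-2-[4-(benzyloxy)phenyl]-3-[3,5-bis(benzyloxy)phenyl]-5-bromo-2,3-dihydro-1-benzofuran (cis), via diazo compound 11 (not isolated)
Conditions: MnO2, CH2Cl2, 0 °C, filtration; Rh2(R-PTAD)4 (1 mol %), CH2Cl2, 0 °C → rt
Reagents that add atoms: none
Why: MnO2 dehydrogenates the hydrazone to the diaryldiazomethane, whose dirhodium carbene inserts into the activated benzylic ether C–H bond in a 1,5-manner (intramolecular enantioselective C–H insertion of a donor/donor carbene); the chiral carboxylate ligands select the carbene face and set C3, and the concerted, hydride-transfer-like transition state places the two aryl groups cis and sets C2.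

Step 7
Reactants: 12 the cis-dihydrobenzofuran
Product: 13 (2R,3R)-7-(benzyloxy)-2-[4-(benzyloxy)phenyl]-3-[3,5-bis(benzyloxy)phenyl]-5-bromo-2,3-dihydro-1-benzofuran (trans)
Conditions: TFA, CH2Cl2, 0 °C → rt
Reagents that add atoms: none
Why: The acid reversibly ionises the C2–O bond to a cation stabilised by the 4-benzyloxyphenyl group and the phenol recloses to the more stable trans isomer (acid-catalysed C2 epimerisation of a 2-aryl-2,3-dihydrobenzofuran), while C3 is not touched and keeps the configuration set in step 6.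

Step 8
Reactants: 6 1,3-bis(benzyloxy)-5-bromobenzene
Product: 15 2,4-bis(benzyloxy)-6-bromobenzaldehyde, via iminium salt 14 (not isolated)
Conditions: POCl3, DMF, 0 → 80 °C; then H2O
Reagents that add atoms: N,N-dimethylformamide, CN(C)C=O; water, O
Why: Vilsmeier–Haack formylation occurs para to one benzyloxy group and ortho to the other, at the less congested position next to bromine and not between the two ether groups.

Step 9
Reactants: 15 2,4-bis(benzyloxy)-6-bromobenzaldehyde
Product: 16 4-(benzyloxy)-2-bromo-6-hydroxybenzaldehyde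
Conditions: MgBr2·OEt2, toluene/Et2O, 80 °C; dil. aq. HCl
Reagents that add atoms: none
Why: MgBr2 chelates the formyl oxygen and the ortho ether oxygen, and bromide cleaves only that benzyl group (chelation-directed ortho-debenzylation), which leaves the para benzyl ether in place.

Step 10
Reactants: 13 the trans bromo-dihydrobenzofuran; 16 4-(benzyloxy)-2-bromo-6-hydroxybenzaldehyde
Product: 19 (DHB 2-yl)[4-(benzyloxy)-2-bromo-6-hydroxyphenyl]methanol (both carbinol epimers), via DHB 2 Grignard reagent 17 (not isolated), via sodium phenoxide 18 (not isolated)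
Conditions: 13, Mg, LiCl, THF, 25 °C; 16, NaH, THF, 0 °C; combine, −40 → 0 °C; H2O
Reagents that add atoms: none
Why: Magnesium inserts into the C–Br bond of 13 and the aryl Grignard reagent adds to the aldehyde, whose phenol is masked as its sodium salt so that no organometallic is wasted; the ring B bromide does not exchange with an arylmagnesium species, and the carbinol centre is formed without control because it becomes trigonal in step 15.

Step 11
Reactants: 19 the ortho-hydroxybenzhydrol
Product: 20 5-(benzyloxy)-3-bromo-2-[(DHB 2-yl)(4-methylbenzenesulfonyl)methyl]phenol (both epimers at the sulfonyl carbon)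
Conditions: TolSO2H, MgSO4, CH2Cl2, rt
Reagents that add atoms: p-toluenesulfinic acid, Cc1ccc(cc1)S(=O)O
Why: The sulfinic acid ionises the ortho-hydroxy, para-benzyloxy benzhydrol and sulfinate captures the protonated quinone methide at sulfur (SN1 sulfone formation); with bromine and not a styryl group ortho to the cationic carbon no pentadienyl cation is available for Nazarov-type closure, and the sulfonyl carbon needs no control.

Step 12
Reactants: 21 (2R,5R)-hexane-2,5-diol
Product: 22 (2R,5R)-hexane-2,5-diyl dimethanesulfonate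
Conditions: MsCl, Et3N, CH2Cl2, 0 °C
Reagents that add atoms: methanesulfonyl chloride, CS(=O)(=O)Cl
Why: Mesylation of both secondary alcohols, which leaves the configuration at carbon unchanged.

Step 13
Reactants: 22 the dimesylate
Product: 23 (2S,5S)-2,5-dimethylthiolane
Conditions: Na2S·9H2O, EtOH, rt → 50 °C
Reagents that add atoms: sodium sulfide, [Na+].[Na+].[S-2]
Why: Sulfide displaces both mesylates by SN2 (the second intramolecular, 5-exo-tet) with inversion at each carbon, so the (2R,5R)-dimesylate gives the (2S,5S)-thiolane.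

Step 14
Reactants: 23 (2S,5S)-2,5-dimethylthiolane; 4 4-(benzyloxy)benzyl chloride
Product: 24 (2S,5S)-1-[4-(benzyloxy)benzyl]-2,5-dimethylthiolan-1-ium tetrafluoroborate
Conditions: AgBF4, CH2Cl2, 0 °C → rt, dark
Reagents that add atoms: silver tetrafluoroborate, [Ag+].F[B-](F)(F)F
Why: S-Alkylation of the sulfide by the benzylic chloride, driven by precipitation of AgCl; because the thiolane is C2-symmetric its two sulfur lone pairs are equivalent and a single sulfonium salt forms.

Step 15
Reactants: 20 the sulfone; 24 the sulfonium tetrafluoroborate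
Product: 28 (2S,3S)-6-(benzyloxy)-2-[4-(benzyloxy)phenyl]-4-bromo-3-(DHB 2-yl)-2,3-dihydro-1-benzofuran, via ortho-quinone methide 25 (not isolated), via sulfonium ylide 26 (not isolated), via betaine 27 (not isolated)
Conditions: 24 (1.5 equiv), Cs2CO3 (3 equiv), MeCN/CH2Cl2, −20 °C → rt
Reagents that add atoms: none
Why: Cs2CO3 deprotonates the phenol of 20, which expels toluenesulfinate to give the ortho-quinone methide 25, and deprotonates 24 to the semi-stabilised ylide 26; the ylide carbon adds to the methide carbon (the future C3) in a 1,4-addition that restores the aromaticity of ring B and gives the phenoxide–sulfonium betaine 27. The phenoxide then displaces the thiolane at the former ylide carbon with inversion, a 5-exo-tet SN2 closure that forms C2–O1 and the dihydrofuran ring of DHB 1. The closest known reaction is the (4+1) annulation of ortho-quinone methides released from 2-(1-sulfonylalkyl)phenols with sulfonium ylides, which gives trans-2,3-disubstituted dihydrobenzofurans. C2 is set by the C2-symmetric thiolane (reagent control: the aryl group of the ylide lies syn to the sulfur lone pair and the methide approaches the face away from the methyl group cis to the ylide carbon), and C3 follows from C2 because the anti betaine, with ring C and ring D apart, forms preferentially and is the one that closes, so the ring should be trans. The step needs C–C bond formation ahead of O-benzylation of the phenoxide, face selectivity at the ylide carbon and a trans ring; fast loss of sulfinate keeps the phenoxide concentration low, the two centres of DHB 2 are too remote to oppose the reagent, and bromine in place of a styryl group at C4 leaves the methide carbon accessible.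

Step 16
Reactants: 29 4-(benzyloxy)benzaldehyde
Product: 30 1-(benzyloxy)-4-ethenylbenzene
Conditions: Ph3PCH3Br, KOtBu, THF, 0 °C → rt
Reagents that add atoms: methyltriphenylphosphonium bromide, C[P+](c1ccccc1)(c1ccccc1)c1ccccc1.[Br-]
Why: Wittig methylenation of the aromatic aldehyde.

Step 17
Reactants: 28 the 4-bromo-dihydrobenzofuran; 30 1-(benzyloxy)-4-ethenylbenzene
Product: 31 hexa-O-benzyl ether of the target
Conditions: Pd(P(t-Bu)3)2 (5 mol %), Cy2NMe, 1,4-dioxane, 80 °C
Reagents that add atoms: none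
Why: Mizoroki–Heck reaction: oxidative addition of the C4–Br bond to the zerovalent palladium catalyst, insertion of the styrene at its terminal carbon and syn β-hydride elimination give the (E)-stilbene, and the bulky electron-rich phosphine allows a temperature low enough to protect the C3 benzylic centre.

Step 18
Reactants: 31 hexa-O-benzyl ether of the target
Product: 32 the target, (2S,3S)-3-[(2R,3R)-3-(3,5-dihydroxyphenyl)-7-hydroxy-2-(4-hydroxyphenyl)-2,3-dihydro-1-benzofuran-5-yl]-2-(4-hydroxyphenyl)-4-[(E)-2-(4-hydroxyphenyl)ethenyl]-2,3-dihydro-1-benzofuran-6-ol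
Conditions: BCl3, pentamethylbenzene, CH2Cl2, −78 °C; MeOH, then H2O
Reagents that add atoms: none
Why: BCl3 cleaves the six aryl benzyl ethers at −78 °C while pentamethylbenzene traps the benzyl cations by Friedel–Crafts alkylation, so that neither the stilbene nor the electron-rich rings are benzylated and the two trans dihydrofuran rings, already the more stable isomers, are not disturbed.

**Compound list**

1 | 5-bromo-2,3-dihydroxybenzaldehyde | O=Cc1cc(Br)cc(O)c1O | starting material
2 | disodium 5-bromo-3-formylbenzene-1,2-diolate | [Na+].[Na+].[O-]c1cc(Br)cc(C=O)c1[O-] | intermediate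
3 | 3-(benzyloxy)-5-bromo-2-hydroxybenzaldehyde | O=Cc1cc(Br)cc(OCc2ccccc2)c1O | intermediate
4 | 4-(benzyloxy)benzyl chloride | ClCc1ccc(OCc2ccccc2)cc1 | starting material
5 | 3-(benzyloxy)-2-{[4-(benzyloxy)benzyl]oxy}-5-bromobenzaldehyde | O=Cc1cc(Br)cc(OCc2ccccc2)c1OCc1ccc(OCc2ccccc2)cc1 | intermediate
6 | 1,3-bis(benzyloxy)-5-bromobenzene | Brc1cc(OCc2ccccc2)cc(OCc2ccccc2)c1 | starting material
7 | [3,5-bis(benzyloxy)phenyl]magnesium bromide | Br[Mg]c1cc(OCc2ccccc2)cc(OCc2ccccc2)c1 | intermediate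
8 | {3-(benzyloxy)-2-{[4-(benzyloxy)benzyl]oxy}-5-bromophenyl}[3,5-bis(benzyloxy)phenyl]methanol, racemic | OC(c1cc(Br)cc(OCc2ccccc2)c1OCc1ccc(OCc2ccccc2)cc1)c1cc(OCc2ccccc2)cc(OCc2ccccc2)c1 | intermediate
9 | {3-(benzyloxy)-2-{[4-(benzyloxy)benzyl]oxy}-5-bromophenyl}[3,5-bis(benzyloxy)phenyl]methanone | O=C(c1cc(Br)cc(OCc2ccccc2)c1OCc1ccc(OCc2ccccc2)cc1)c1cc(OCc2ccccc2)cc(OCc2ccccc2)c1 | intermediate
10 | hydrazone of ketone 9 (E/Z mixture) | NN=C(c1cc(Br)cc(OCc2ccccc2)c1OCc1ccc(OCc2ccccc2)cc1)c1cc(OCc2ccccc2)cc(OCc2ccccc2)c1 | intermediate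
11 | diazo compound from hydrazone 10, aryl[3,5-bis(benzyloxy)phenyl]diazomethane | [N-]=[N+]=C(c1cc(Br)cc(OCc2ccccc2)c1OCc1ccc(OCc2ccccc2)cc1)c1cc(OCc2ccccc2)cc(OCc2ccccc2)c1 | intermediate
12 | (2S,3R)-7-(benzyloxy)-2-[4-(benzyloxy)phenyl]-3-[3,5-bis(benzyloxy)phenyl]-5-bromo-2,3-dihydro-1-benzofuran (cis) | Brc1cc(OCc2ccccc2)c3c(c1)[C@@H](c1cc(OCc2ccccc2)cc(OCc2ccccc2)c1)[C@@H](c1ccc(OCc2ccccc2)cc1)O3 | intermediate
13 | (2R,3R)-7-(benzyloxy)-2-[4-(benzyloxy)phenyl]-3-[3,5-bis(benzyloxy)phenyl]-5-bromo-2,3-dihydro-1-benzofuran (trans) | Brc1cc(OCc2ccccc2)c3c(c1)[C@@H](c1cc(OCc2ccccc2)cc(OCc2ccccc2)c1)[C@H](c1ccc(OCc2ccccc2)cc1)O3 | intermediate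
14 | N-[2,4-bis(benzyloxy)-6-bromobenzylidene]-N-methylmethanaminium chloride | C[N+](C)=Cc1c(Br)cc(OCc2ccccc2)cc1OCc1ccccc1.[Cl-] | intermediate
15 | 2,4-bis(benzyloxy)-6-bromobenzaldehyde | O=Cc1c(Br)cc(OCc2ccccc2)cc1OCc1ccccc1 | intermediate
16 | 4-(benzyloxy)-2-bromo-6-hydroxybenzaldehyde | O=Cc1c(Br)cc(OCc2ccccc2)cc1O | intermediate
17 | (DHB 2-yl)magnesium bromide, the Grignard reagent of 13 | Br[Mg]c1cc(OCc2ccccc2)c3c(c1)[C@@H](c1cc(OCc2ccccc2)cc(OCc2ccccc2)c1)[C@H](c1ccc(OCc2ccccc2)cc1)O3 | intermediate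
18 | sodium 5-(benzyloxy)-3-bromo-2-formylphenolate | [Na+].[O-]c1cc(OCc2ccccc2)cc(Br)c1C=O | intermediate
19 | (DHB 2-yl)[4-(benzyloxy)-2-bromo-6-hydroxyphenyl]methanol, both carbinol epimers | OC(c4c(O)cc(OCc5ccccc5)cc4Br)c1cc(OCc2ccccc2)c3c(c1)[C@@H](c1cc(OCc2ccccc2)cc(OCc2ccccc2)c1)[C@H](c1ccc(OCc2ccccc2)cc1)O3 | intermediate
20 | 5-(benzyloxy)-3-bromo-2-[(DHB 2-yl)(4-methylbenzenesulfonyl)methyl]phenol, both epimers at the sulfonyl carbon | Cc1ccc(cc1)S(=O)(=O)C(c4c(O)cc(OCc5ccccc5)cc4Br)c1cc(OCc2ccccc2)c3c(c1)[C@@H](c1cc(OCc2ccccc2)cc(OCc2ccccc2)c1)[C@H](c1ccc(OCc2ccccc2)cc1)O3 | intermediate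
21 | (2R,5R)-hexane-2,5-diol | C[C@@H](O)CC[C@@H](C)O | starting material
22 | (2R,5R)-hexane-2,5-diyl dimethanesulfonate | C[C@@H](OS(C)(=O)=O)CC[C@@H](C)OS(C)(=O)=O | intermediate
23 | (2S,5S)-2,5-dimethylthiolane | C[C@H]1CC[C@H](C)S1 | intermediate
24 | (2S,5S)-1-[4-(benzyloxy)benzyl]-2,5-dimethylthiolan-1-ium tetrafluoroborate | C[C@H]1CC[C@H](C)[S+]1Cc1ccc(OCc2ccccc2)cc1.F[B-](F)(F)F | intermediate
25 | ortho-quinone methide, 3-(benzyloxy)-5-bromo-6-[(DHB 2-yl)methylidene]cyclohexa-2,4-dien-1-one | O=C4C=C(OCc5ccccc5)C=C(Br)C4=Cc1cc(OCc2ccccc2)c3c(c1)[C@@H](c1cc(OCc2ccccc2)cc(OCc2ccccc2)c1)[C@H](c1ccc(OCc2ccccc2)cc1)O3 | intermediate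
26 | sulfonium ylide of 24, (2S,5S)-2,5-dimethylthiolanium [4-(benzyloxy)phenyl]methanide | C[C@H]1CC[C@H](C)[S+]1[CH-]c1ccc(OCc2ccccc2)cc1 | intermediate
27 | anti betaine, the phenoxide bearing at the benzylic carbon (future C3) the DHB 2-yl group and the CH[4-(benzyloxy)phenyl] carbon (future C2) bonded to the (2S,5S)-2,5-dimethylthiolanium sulfur | [O-]c4cc(OCc5ccccc5)cc(Br)c4[C@H](c1cc(OCc2ccccc2)c3c(c1)[C@@H](c1cc(OCc2ccccc2)cc(OCc2ccccc2)c1)[C@H](c1ccc(OCc2ccccc2)cc1)O3)[C@H](c1ccc(OCc2ccccc2)cc1)[S+]1[C@@H](C)CC[C@@H]1C | intermediate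
28 | (2S,3S)-6-(benzyloxy)-2-[4-(benzyloxy)phenyl]-4-bromo-3-(DHB 2-yl)-2,3-dihydro-1-benzofuran | Brc4cc(OCc5ccccc5)cc6c4[C@H](c1cc(OCc2ccccc2)c3c(c1)[C@@H](c1cc(OCc2ccccc2)cc(OCc2ccccc2)c1)[C@H](c1ccc(OCc2ccccc2)cc1)O3)[C@@H](c1ccc(OCc2ccccc2)cc1)O6 | intermediate
29 | 4-(benzyloxy)benzaldehyde | O=Cc1ccc(OCc2ccccc2)cc1 | starting material
30 | 1-(benzyloxy)-4-ethenylbenzene | C=Cc1ccc(OCc2ccccc2)cc1 | intermediate
31 | hexa-O-benzyl ether of the target, (2S,3S)-6-(benzyloxy)-2-[4-(benzyloxy)phenyl]-4-{(E)-2-[4-(benzyloxy)phenyl]ethenyl}-3-(DHB 2-yl)-2,3-dihydro-1-benzofuran | c1ccccc1COc7ccc(/C=C/c4cc(OCc5ccccc5)cc6c4[C@H](c1cc(OCc2ccccc2)c3c(c1)[C@@H](c1cc(OCc2ccccc2)cc(OCc2ccccc2)c1)[C@H](c1ccc(OCc2ccccc2)cc1)O3)[C@@H](c1ccc(OCc2ccccc2)cc1)O6)cc7 | intermediate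
32 | (2S,3S)-3-[(2R,3R)-3-(3,5-dihydroxyphenyl)-7-hydroxy-2-(4-hydroxyphenyl)-2,3-dihydro-1-benzofuran-5-yl]-2-(4-hydroxyphenyl)-4-[(E)-2-(4-hydroxyphenyl)ethenyl]-2,3-dihydro-1-benzofuran-6-ol | Oc1ccc(/C=C/c2cc(O)cc3c2[C@H](c2cc(O)c4c(c2)[C@@H](c2cc(O)cc(O)c2)[C@H](c2ccc(O)cc2)O4)[C@@H](c2ccc(O)cc2)O3)cc1 | target

**Totals**

Total step count: 18. Longest linear sequence: 12 steps (1 to 7, 10, 11, 15, 17, 18).

**Steps most likely to fail**

Step 15. The ylide may add slowly or with poor facial control at the crowded methide carbon, and the salt may be consumed by benzylation of phenoxide or sulfinate. The fallback replaces the annulation by a carbene C–H insertion, as used for DHB 2. It sets out from 19 and comes back at 28.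
- The phenol of 19 is alkylated with chloride 4 (K2CO3, DMF) to give the ether alcohol F1.
- MnO2 oxidises it to the ketone F2, and hydrazine converts this to the hydrazone F3.
- MnO2 gives the diazo compound F4, which Rh2(S-PTAD)4 should convert by insertion into the benzylic ether C–H bond to the cis-(2R,3S)-dihydrobenzofuran F5.
- TFA in CH2Cl2 then epimerises C2 to the trans isomer 28.

Step 6. The hindered diazo compound may form azine or carbene dimer, and the insertion may proceed with low or opposite enantioselectivity. The fallback applies the annulation of step 15 to DHB 2. It sets out from 3 and comes back at 13, so steps 2 and 4 to 7 fall away.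
- Grignard reagent 7 (2.2 equiv, the first equivalent deprotonating the phenol) adds to 3 to give the diol F6, and TolSO2H converts this to the sulfone F7.
- The enantiomeric salt is made from commercial (2S,5S)-hexane-2,5-diol, C[C@H](O)CC[C@H](C)O, as in steps 12 to 14, through the dimesylate F8, (2R,5R)-2,5-dimethylthiolane F9 and the (2R,5R)-sulfonium tetrafluoroborate F10.
- Cs2CO3 releases the ortho-quinone methide F11 and the ylide F12, which should combine through the betaine F13 to give trans-(2R,3R)-13 directly.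
- This run also tests the sense of induction assumed for step 15.

Step 17. After oxidative addition the palladium may migrate to the C3 benzylic position, arylate ring C intramolecularly, or insert the styrene with the wrong regiochemistry. The fallback replaces the palladium coupling by a carbonyl olefination. It sets out from 28 and comes back at 31.
- Bromine–lithium exchange with n-BuLi at −78 °C gives the aryllithium F14, which DMF converts to the 4-carbaldehyde F15.
- Arbuzov reaction of chloride 4 with P(OEt)3 gives diethyl [4-(benzyloxy)benzyl]phosphonate F16.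
- Horner–Wadsworth–Emmons reaction of F15 with F16 (KOtBu, THF) should give the (E)-stilbene 31.

**Further compounds**

F1 | step 15 | (DHB 2-yl){4-(benzyloxy)-2-{[4-(benzyloxy)benzyl]oxy}-6-bromophenyl}methanol | OC(c4c(OCc5ccc(OCc6ccccc6)cc5)cc(OCc5ccccc5)cc4Br)c1cc(OCc2ccccc2)c3c(c1)[C@@H](c1cc(OCc2ccccc2)cc(OCc2ccccc2)c1)[C@H](c1ccc(OCc2ccccc2)cc1)O3
F2 | step 15 | (DHB 2-yl){4-(benzyloxy)-2-{[4-(benzyloxy)benzyl]oxy}-6-bromophenyl}methanone | O=C(c4c(OCc5ccc(OCc6ccccc6)cc5)cc(OCc5ccccc5)cc4Br)c1cc(OCc2ccccc2)c3c(c1)[C@@H](c1cc(OCc2ccccc2)cc(OCc2ccccc2)c1)[C@H](c1ccc(OCc2ccccc2)cc1)O3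
F3 | step 15 | hydrazone of ketone F2 | NN=C(c4c(OCc5ccc(OCc6ccccc6)cc5)cc(OCc5ccccc5)cc4Br)c1cc(OCc2ccccc2)c3c(c1)[C@@H](c1cc(OCc2ccccc2)cc(OCc2ccccc2)c1)[C@H](c1ccc(OCc2ccccc2)cc1)O3
F4 | step 15 | diazo compound from hydrazone F3 | [N-]=[N+]=C(c4c(OCc5ccc(OCc6ccccc6)cc5)cc(OCc5ccccc5)cc4Br)c1cc(OCc2ccccc2)c3c(c1)[C@@H](c1cc(OCc2ccccc2)cc(OCc2ccccc2)c1)[C@H](c1ccc(OCc2ccccc2)cc1)O3
F5 | step 15 | (2R,3S)-6-(benzyloxy)-2-[4-(benzyloxy)phenyl]-4-bromo-3-(DHB 2-yl)-2,3-dihydro-1-benzofuran (cis) | Brc4cc(OCc5ccccc5)cc6c4[C@H](c1cc(OCc2ccccc2)c3c(c1)[C@@H](c1cc(OCc2ccccc2)cc(OCc2ccccc2)c1)[C@H](c1ccc(OCc2ccccc2)cc1)O3)[C@H](c1ccc(OCc2ccccc2)cc1)O6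
F6 | step 6 | [3-(benzyloxy)-5-bromo-2-hydroxyphenyl][3,5-bis(benzyloxy)phenyl]methanol | OC(c1cc(Br)cc(OCc2ccccc2)c1O)c1cc(OCc2ccccc2)cc(OCc2ccccc2)c1
F7 | step 6 | 2-(benzyloxy)-4-bromo-6-{[3,5-bis(benzyloxy)phenyl](4-methylbenzenesulfonyl)methyl}phenol | Cc1ccc(cc1)S(=O)(=O)C(c1cc(Br)cc(OCc2ccccc2)c1O)c1cc(OCc2ccccc2)cc(OCc2ccccc2)c1
F8 | step 6 | (2S,5S)-hexane-2,5-diyl dimethanesulfonate | C[C@H](OS(C)(=O)=O)CC[C@H](C)OS(C)(=O)=O
F9 | step 6 | (2R,5R)-2,5-dimethylthiolane | C[C@@H]1CC[C@@H](C)S1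
F10 | step 6 | (2R,5R)-1-[4-(benzyloxy)benzyl]-2,5-dimethylthiolan-1-ium tetrafluoroborate | C[C@@H]1CC[C@@H](C)[S+]1Cc1ccc(OCc2ccccc2)cc1.F[B-](F)(F)F
F11 | step 6 | ortho-quinone methide, 2-(benzyloxy)-4-bromo-6-{[3,5-bis(benzyloxy)phenyl]methylidene}cyclohexa-2,4-dien-1-one | O=C1C(OCc2ccccc2)=CC(Br)=CC1=Cc1cc(OCc2ccccc2)cc(OCc2ccccc2)c1
F12 | step 6 | sulfonium ylide of F10 | C[C@@H]1CC[C@@H](C)[S+]1[CH-]c1ccc(OCc2ccccc2)cc1
F13 | step 6 | anti betaine leading to 13 | [O-]c1c(OCc2ccccc2)cc(Br)cc1[C@@H](c1cc(OCc2ccccc2)cc(OCc2ccccc2)c1)[C@@H](c1ccc(OCc2ccccc2)cc1)[S+]1[C@H](C)CC[C@H]1C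
F14 | step 17 | aryllithium from 28, lithium at C4 | [Li]c4cc(OCc5ccccc5)cc6c4[C@H](c1cc(OCc2ccccc2)c3c(c1)[C@@H](c1cc(OCc2ccccc2)cc(OCc2ccccc2)c1)[C@H](c1ccc(OCc2ccccc2)cc1)O3)[C@@H](c1ccc(OCc2ccccc2)cc1)O6
F15 | step 17 | (2S,3S)-6-(benzyloxy)-2-[4-(benzyloxy)phenyl]-3-(DHB 2-yl)-2,3-dihydro-1-benzofuran-4-carbaldehyde | O=Cc4cc(OCc5ccccc5)cc6c4[C@H](c1cc(OCc2ccccc2)c3c(c1)[C@@H](c1cc(OCc2ccccc2)cc(OCc2ccccc2)c1)[C@H](c1ccc(OCc2ccccc2)cc1)O3)[C@@H](c1ccc(OCc2ccccc2)cc1)O6
F16 | step 17 | diethyl [4-(benzyloxy)benzyl]phosphonate | CCOP(=O)(OCC)Cc1ccc(OCc2ccccc2)cc1
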